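**Assumptions (one line each)**
- The target is the trans-(1S,2R) 1-aryl-1,2-dihydronaphthalene. I checked the SMILES: C1 is S, C2 is R, and Ar and CH2OH are on opposite faces.
- Both phenols are carried as allyl ethers, because the final diol is acid-sensitive and hydrogenolysis risks the styrenyl C=C.

**Retrosynthesis**
- The target comes from removing two allyl groups from a diol, which comes from reducing a diester/imide.
- The ring is closed last, by cationic Friedel–Crafts cyclisation of an Evans syn-aldol carbinol onto the Z-aryl alkene of a Stobbe half-ester. This forms C1–C8a, and C1 ends up trans to C2.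
- The C2 stereocentre comes from the (S)-benzyl oxazolidinone auxiliary in the aldol. The Stobbe reaction gives the (E)-half-ester, which places Ar cis to CH2 as the ring closure needs.
- Both aryl units come from the same aldehyde, O-allylvanillin, used in the Stobbe step and in the aldol.

**Step 1**
Reactants: 1 vanillin; 2 allyl bromide
Product: 3 4-allyloxy-3-methoxybenzaldehyde
Conditions: K2CO3, DMF, 60 °C
Reagents that add atoms: none (allyl bromide is listed as a reactant)
Why: Williamson O-allylation of the phenol gives a base-stable and acid-stable protecting group that Pd(0) can remove later.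

**Step 2**
Reactants: 3; 4 diethyl succinate
Product: 5 (E)-ethyl hydrogen 2-[(4-allyloxy-3-methoxyphenyl)methylidene]succinate, i.e. ArCH=C(CO2Et)CH2CO2H with Ar trans to CO2Et
Conditions: KOt-Bu, t-BuOH, reflux; then aq. HCl
Reagents that add atoms: none
Why: The Stobbe condensation gives the (E)-half-ester, so the aryl group is cis to CH2CO2H, which is the geometry needed to close the six-membered ring.

**Step 3**
Reactants: 5; 6 (S)-4-benzyloxazolidin-2-one
Product: 7 the N-acyl oxazolidinone of 5
Conditions: PivCl, Et3N, THF, –20 °C; then 6, LiCl, rt
Reagents that add atoms: none (the pivaloyl group leaves as pivalic acid)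
Why: Acylation through the mixed anhydride is selective for the CH2CO2H carbonyl, the conjugated ethyl ester and the alkene are untouched, and the auxiliary is now in place for the aldol.

**Step 4**
Reactants: 7; 3
Product: 8 the syn-aldol adduct, with acyl C2 = S and carbinol = S
Conditions: Bu2BOTf, i-Pr2NEt, CH2Cl2, –78 → 0 °C; then H2O2, pH 7 buffer
Reagents that add atoms: none (the new OH oxygen comes from the aldehyde)
Why: Evans syn aldol through the Z-boron enolate and a Zimmerman–Traxler transition state. The (S)-benzyl auxiliary sets C2; it becomes R in the target after CIP re-ranking with no change in spatial arrangement. The boron enolate forms only at the imide, not at the ester.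

**Step 5**
Reactant: 8
Product: 9 the 1-aryl-1,2-dihydronaphthalene imide/ester, (1S,2R), trans
Conditions: BF3·OEt2, CH2Cl2, –20 → 0 °C
Reagents that add atoms: none (water is lost)
Why: The p-allyloxybenzylic carbinol ionises, and the Z-aryl ring attacks para to its OMe in an intramolecular Friedel–Crafts cyclisation. This gives the 6-OMe/7-OAllyl pattern of the target. The carbinol stereocentre is destroyed, and C1 is set trans to C2 through the pseudo-diaxial half-chair. Allyl ethers, ester and imide survive at low temperature.

**Step 6**
Reactant: 9
Product: 10 the diallyl ether diol, (1S,2R)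
Conditions: LiAlH4, THF, 0 °C
Reagents that add atoms: none (only hydride and H)
Why: Hydride reduction takes both the imide and the conjugated ester to CH2OH and releases auxiliary 6 for recovery. The trisubstituted alkene, aryl allyl ethers and both stereocentres are untouched.

**Step 7**
Reactant: 10
Product: 11 the target
Conditions: Pd(PPh3)4 (5 mol%), K2CO3, MeOH, rt
Reagents that add atoms: none
Why: Pd(0) π-allyl deallylation is neutral, so the acid-sensitive allylic diol and the styrenyl alkene are preserved and no stereocentre is touched.

**Compound list**

| No. | Name | SMILES | Role |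
|---|---|---|---|
| 1 | vanillin | COc1cc(C=O)ccc1O | starting material |
| 2 | allyl bromide | C=CCBr | starting material |
| 3 | 4-allyloxy-3-methoxybenzaldehyde | COc1cc(C=O)ccc1OCC=C | intermediate |
| 4 | diethyl succinate | CCOC(=O)CCC(=O)OCC | starting material |
| 5 | (E)-Stobbe half-ester | CCOC(=O)/C(=C/c1ccc(OCC=C)c(OC)c1)CC(=O)O | intermediate |
| 6 | (S)-4-benzyloxazolidin-2-one | O=C1N[C@@H](Cc2ccccc2)CO1 | starting material |
| 7 | N-acyl oxazolidinone | CCOC(=O)/C(=C/c1ccc(OCC=C)c(OC)c1)CC(=O)N2[C@@H](Cc3ccccc3)COC2=O | intermediate |
| 8 | Evans syn-aldol adduct | CCOC(=O)/C(=C/c1ccc(OCC=C)c(OC)c1)[C@H](C(=O)N2[C@@H](Cc3ccccc3)COC2=O)[C@H](O)c4ccc(OCC=C)c(OC)c4 | intermediate |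
| 9 | cyclised dihydronaphthalene imide/ester | COc1cc([C@H]2c3cc(OCC=C)c(OC)cc3C=C(C(=O)OCC)[C@@H]2C(=O)N4[C@@H](Cc5ccccc5)COC4=O)ccc1OCC=C | intermediate |
| 10 | diallyl ether diol | COc1cc([C@H]2c3cc(OCC=C)c(OC)cc3C=C(CO)[C@@H]2CO)ccc1OCC=C | intermediate |
| 11 | target | COc1cc([C@H]2c3cc(O)c(OC)cc3C=C(CO)[C@@H]2CO)ccc1O | target |

**Totals**
- Total steps: 7.
- Longest linear sequence: 7 (1 → 3 → 5 → 7 → 8 → 9 → 10 → 11).

**Three steps most likely to fail**
1. **Step 5 (cyclisation).** The cinnamate-type arene is deactivated, the cation can be captured by the ester carbonyl to give a lactone, C2 can epimerise, and the trans selectivity may be modest.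
   - Fallback: hydrogenate the Stobbe alkene early, using a benzyl group in place of allyl. Cyclise the more nucleophilic saturated arene to the trans tetralin. Then install C3=C4 by ester-enolate selenation and selenoxide elimination.
2. **Step 4 (Evans aldol).** The β,γ-unsaturated, α-branched imide may isomerise into conjugation or give low dr.
   - Fallback: drop the auxiliary aldol. Build the racemic trans-dihydronaphthalene lactone by intramolecular dehydro-Diels–Alder of the arylpropiolate ester of (E)-4-allyloxy-3-methoxycinnamyl alcohol. Reduce it with LiAlH4, then separate the enantiomers of the diol by chiral HPLC.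
3. **Step 6 (LiAlH4).** It may 1,4-reduce the unsaturated ester, over-reduce the auxiliary, or epimerise C2.
   - Fallback: remove the auxiliary first with LiOOH and esterify with TMSCHN2. Then reduce the resulting diester with DIBAL-H, which is 1,2-selective.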